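## The problem

Target 31 is made of two trans-fused oxepane–cyclohexane bicycles, rings A/B and rings D/C, joined through the C12–C13 bridge between C11 and C14. Numbering follows the chain: ring A = O1, C2(Me2), C3, C4, C5, C6(Me), C7; ring B = C6–C11; ring C = C14–C19; ring D = C19–C23 plus the oxygen on C18. There are nine stereocentres (C3, C6, C7, C11 and C14, C15, C18, C19, C22), and the carbon skeletons of the two halves are identical and of the same handedness. The quaternary carbons C6 and C19 are the anchors: once fixed, they can direct the C7/C18 carbinols (ketone reduction), the C11/C14 centres (equatorial bridge next to a ketone) and the C15 carbinol (attack anti to the syn-axial C19 methyl), whereas C3 and C22 are too remote and need reagent control. The halves differ at two remote sites that are paired: a free C3 hydroxyl with the C10 exocyclic methylene in one, the C22 acetate with the axial tertiary C15 acetate in the other, so any route through a symmetric intermediate must assign four groups to the right halves. The tertiary acetate (ionisation, elimination), the 1,1-disubstituted alkene (acid, electrophiles), the free hydroxyl beside two esters (no global ester cleavage at the end) and the epoxides that precede the oxepanes limit the late chemistry. Rings B and C are each a six-membered carbocycle with a methyl-bearing quaternary carbon (C6, C19) flanked by an oxygenated carbon (C7, C18) and by the carbon that carries the bridge (C11, C14). This is a bibenzyl of two 2-methoxybenzoic acids in disguise, whose ipso carbons can both be methylated reductively. Below, α is the face of ring B or C that carries the angular methyl and β the opposite face.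

## Retrosynthesis

**O1–C2 (ring A), 31 from 30.** The last bond cut is the ring A ether. Closing it by 7-endo opening of the (R)-epoxide in hydroxy epoxide 30 releases the C3 hydroxyl in the final operation, so it never needs protection beside the two acetates. The forward step must open the epoxide at its tertiary carbon and leave the methylene and both esters alone.

**The gate and ring D, 30 from 29, 29 from 27.** If both oxepanes were closed at once, C3-OH and C22-OH would be indistinguishable. In 27 and 29 the C7 oxygen and the C10 methylene are tied together as a bridged iodo ether, which only the half that owns the methylene can form. The pairing of the four differentiating groups is therefore structural, not statistical. With the gate in place, ring D is closed (O–C23) and C22-OH acetylated; zinc then returns the C7 hydroxyl and the alkene.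

**Ring B against ring C, 27 from 25, 25 from 23, 23 from 22.** The C10 methylene and the C15 methyl carbinol are both cut back to ketones of the C2-symmetric bis-epoxy diketone 22. One equivalent of ylide gives 23, the only statistical step, on a symmetric substrate that can give only one mono-olefin. Methyllithium followed by acetic anhydride gives 25.

**Side chains and ring ketones, 22 back to 13.** The epoxides of 22 come from the trisubstituted alkenes of 21. The C3–C4 and C21–C22 bonds come from B-alkyl Suzuki coupling of the vinyl groups of 17 with bromide 18, and the vinyl groups from aldehydes 16. C5 and C20 are neopentyl, which rules out SN2 alkylation and speaks for olefination plus cross-coupling. The ring ketones are cut back to the ring alkenes of 13 (via 15); hydroborating these before any side-chain alkene exists removes every alkene-against-alkene selectivity question.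

**Amide and carbinol, 13 back to 9.** C5 and C20 are the former carboxamide carbons (12 to 13). The C7/C18 carbinols are set on the β-keto amides 10 while the amide is still present to chelate (10 to 11), and the ketones are the hydrolysed enol ethers of 9.

**C6–CH3 and C19–CH3, 9 from 6 and 7.** Both quaternary centres are cut at once, returning two aromatic rings. Bibenzyl bis-amide 6 has no stereocentre in its skeleton and carries the auxiliary twice; the forward step must reduce both rings and methylate both enolates with the same facial sense.

**C12–C13, 6 from 4, 4 from 1 and 2.** The bridge is cut to two benzylic carbons of toluamide 4 (through benzylic lithium 5), and 4 to acid 1 and amine 2. Making this bond first, on the simplest compound of the route, avoids any late sp3–sp3 union of two hindered halves.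

## Roads not taken

Alternative 1: Rings D and C would be cut at O–C23 and C14–C19 and formed together in an epoxonium cascade. BF3·OEt2 activates a terminal epoxide, an internal epoxide oxygen closes the oxepane, and an allylsilane terminates at C19 to give the ring C/D diol A1 with a vinyl group on C14.
- Merits: two rings, one C–C bond and the C14/C19 relationship arise in one step, and the C15 tertiary carbinol comes from a chiral-pool tertiary alcohol. The half is born unsymmetrical, so the pairing problem does not exist; in this respect the road is better than the chosen one.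
- Weak points: A1 is only one half. Rings A/B need a second synthesis, and the halves must be joined at C12–C13 by an sp3–sp3 coupling between two hindered centres. The cascade must also hold a chair-like arrangement against boat alternatives to set C14.
- The chosen plan sets against this that every operation builds both halves, that C12–C13 is made at the outset, and that one auxiliary sets both quaternary centres.

Alternative 2: Rings A and B would be cut at O–C2 and C6–C11. Et2AlCl opens a 2,3-epoxide, a 6,7-epoxide oxygen attacks C2, and a 2-(silylmethyl)alkene attacks C6, giving the ring A/B bicycle A2 with the C10 methylene already in place and C12 as a silyloxymethyl group.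
- Merits: A2 carries the free C3 hydroxyl and the exocyclic alkene in final form, with no ketone olefination and no gate. This is better than the chosen route for that half.
- Weak points: C11 is set in the cascade, the ring C/D half must be made separately, and C12, a CH2O carbon in A2, must be turned into a coupling partner for C13.
- The chosen plan pays for its symmetric assembly with the one statistical olefination (step 14) and the gate (steps 16–18).

Alternative 3: Ring C would be cut at C14–C15. A pyrrolidine/acetic acid enamine of a C13 aldehyde adds to a C15 methyl ketone on a preformed oxepane ring D, giving the β-hydroxy aldehyde A3.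
- Merits: the tertiary carbinol and C14 form under mild conditions, and the C13 aldehyde is a direct handle for the bridge. The C15–oxygen bond is made without an organometallic, which is as good as the chosen methyllithium addition.
- Weak points: the harder problem, the quaternary C19 on an oxepane bearing two different chains, is left to earlier steps. The aldol is reversible, so the axial carbinol needed at C15 is not assured, and A3 can dehydrate or revert.
- The chosen plan sets C15 by attack anti to the syn-axial C19 methyl, and makes the quaternary centres in the key step itself.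

Key step: step 3

Assumption: the (S)-auxiliary amide is taken to give the (R) configuration at both new quaternary carbons of 9, as the chelate model predicts; if the extra ortho substituent reverses the sense, the (R)-auxiliary is used and nothing else changes.

## Route

Step 1
Reactants: 1 2-methoxy-6-methylbenzoic acid; 2 (S)-2-(methoxymethyl)pyrrolidine
Product: 4 (S)-(2-methoxy-6-methylphenyl)[2-(methoxymethyl)pyrrolidin-1-yl]methanone, via 2-methoxy-6-methylbenzoyl chloride 3 (not isolated)
Conditions: (COCl)2, cat. DMF, CH2Cl2, 0 °C to rt; then 2, Et3N, CH2Cl2, 0 °C to rt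
Reagents that add atoms: none
Why: Acid chloride formation and amidation; the 2,6-disubstituted acid is too hindered for milder activation, and no stereocentre is touched.

Step 2
Reactants: 4 (two molecules)
Product: 6 1,2-bis{3-methoxy-2-[(S)-2-(methoxymethyl)pyrrolidine-1-carbonyl]phenyl}ethane, via benzylic lithium amide 5 (not isolated)
Conditions: s-BuLi, TMEDA, THF, −78 °C; then CuCl2, −78 °C to rt
Reagents that add atoms: none
Why: Amide-directed lateral lithiation of the ortho methyl group, then oxidative homocoupling of the benzylic organometallic with CuCl2, forms C12–C13; the twisted, doubly ortho-substituted amide resists addition of the base.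

Step 3
Reactants: 6 bibenzyl bis-amide; 7 iodomethane
Product: 9 1,2-bis{(6R)-5-methoxy-6-methyl-6-[(S)-2-(methoxymethyl)pyrrolidine-1-carbonyl]cyclohexa-1,4-dien-1-yl}ethane, via dipotassium bis(amide enolate) 8 (not isolated)
Conditions: K, t-BuOH (one equivalent per ring), NH3(l)/THF, −78 °C; piperylene; then MeI, −78 °C; NH4Cl
Reagents that add atoms: iodomethane (7), CI
Why: Each anisamide ring takes up two electrons from potassium, the dianion is protonated by t-BuOH at the carbon para to the carboxamide (C9, C16), and the remaining potassium amide enolate on each ring is C-methylated at the carbon alpha to the carbonyl (C6, C19) to give the two 1,4-dienes. The closest known reaction is the Birch reduction–alkylation of 2-methoxybenzamides of prolinol ethers, run here twice in one molecule on rings that the CH2CH2 bridge insulates from each other. No ring is closed. Both new quaternary stereocentres are set by the auxiliary: potassium is held between the enolate oxygen and the methoxymethyl arm, the pyrrolidine ring covers one enolate face and iodomethane enters from the other, so one auxiliary gives the same absolute sense at C6 and C19, as the homochiral halves require. The step needs alpha- over gamma-methylation (the carbon bearing the carbonyl carries the highest charge in these dienolates), para protonation (one equivalent of t-BuOH per ring at −78 °C) and survival of the C12–C13 bond (the added electrons sit on the benzamide rings, not on a stabilised benzylic system). Excess metal is destroyed with piperylene before the iodide is added so that the product dienes are not reduced further.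

Step 4
Reactants: 9 bis(diene) bis-amide
Product: 10 1,2-bis{(6R)-6-methyl-5-oxo-6-[(S)-2-(methoxymethyl)pyrrolidine-1-carbonyl]cyclohex-1-en-1-yl}ethane
Conditions: 1 M HCl (aq), THF, rt
Reagents that add atoms: water, O
Why: Acid hydrolysis of the two methyl enol ethers; the C10=C11 and C14=C15 alkenes cannot move into conjugation across the quaternary carbons, and the β-keto amides have no alpha-hydrogen to lose.

Step 5
Reactants: 10 bis(β-keto amide)
Product: 11 1,2-bis{(5R,6R)-5-hydroxy-6-methyl-6-[(S)-2-(methoxymethyl)pyrrolidine-1-carbonyl]cyclohex-1-en-1-yl}ethane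
Conditions: Zn(BH4)2, Et2O/THF, −30 °C
Reagents that add atoms: none
Why: Chelation-controlled reduction of an α,α-disubstituted β-keto amide: zinc bridges the ketone and amide oxygens, which holds the carboxamide pseudo-equatorial and the methyl pseudo-axial. Hydride then adds anti to the methyl and sets C7 and C18 with the hydroxyl α (cis to the methyl, trans to the carboxamide).

Step 6
Reactants: 11 bis(β-hydroxy amide)
Product: 12 1,2-bis{(5R,6R)-5-(tert-butyldimethylsilyloxy)-6-methyl-6-[(S)-2-(methoxymethyl)pyrrolidine-1-carbonyl]cyclohex-1-en-1-yl}ethane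
Conditions: TBSOTf, 2,6-lutidine, CH2Cl2, 0 °C to rt
Reagents that add atoms: tert-butyldimethylsilyl triflate, CC(C)(C)[Si](C)(C)OS(=O)(=O)C(F)(F)F
Why: Silyl triflate silylation of hindered secondary alcohols; the silyl ethers must survive hydride, borane, ylide, palladium and methyllithium before they are removed at step 16.

Step 7
Reactants: 12 bis-silyl ether bis-amide
Product: 13 1,2-bis{(5R,6S)-5-(tert-butyldimethylsilyloxy)-6-(hydroxymethyl)-6-methylcyclohex-1-en-1-yl}ethane
Conditions: LiH2N·BH3 (from NH3·BH3 and LDA), THF, 0 to 40 °C; aq NH4Cl
Reagents that add atoms: none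
Why: Lithium amidotrihydroborate reduces tertiary amides to primary alcohols with C–N cleavage, where aluminium hydrides give amines; the auxiliary is released for recovery and the silyl ethers and ring alkenes are untouched.

Step 8
Reactants: 13 bis(hydroxymethyl) compound
Product: 15 bis-silyl ether tetraol (per ring: C6 methyl α and CH2OH β; C7 OTBS α; C10 OH β; C11 H β), via bis(alkylborane) 14 (not isolated)
Conditions: BH3·THF (excess), THF, 0 °C to rt; then NaOH, H2O2, 0 °C to rt
Reagents that add atoms: hydrogen peroxide, OO
Why: Hydroboration–oxidation puts boron on the less substituted C10/C15 from the β face, anti to the pseudo-axial angular methyl, so hydrogen enters C11/C14 β. The carbinol configuration is immaterial and C11/C14 are secured again at step 12; no side-chain alkene exists yet, so there is no competing alkene.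

Step 9
Reactants: 15 tetraol
Product: 16 bis(hydroxy aldehyde) (as 15 with C5 and C20 as CHO)
Conditions: TEMPO (cat.), PhI(OAc)2, CH2Cl2, rt
Reagents that add atoms: none
Why: Oxoammonium oxidation is selective for primary over secondary alcohols; the aldehyde and the C10/C15 hydroxyl sit diequatorial and cannot form a lactol without chair inversion, so over-oxidation to a lactone is not expected.

Step 10
Reactants: 16 bis(hydroxy aldehyde)
Product: 17 bis(vinyl) diol (C6 and C19 bearing CH=CH2; C10/C15 OH β)
Conditions: Ph3PCH3Br, KOt-Bu (excess), THF, 0 °C to rt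
Reagents that add atoms: methyltriphenylphosphonium bromide, C[P+](c1ccccc1)(c1ccccc1)c1ccccc1.[Br-]
Why: Wittig methylenation of α-quaternary aldehydes, which have no alpha-hydrogen to epimerise; the excess ylide covers the free hydroxyls.

Step 11
Reactants: 17 bis(vinyl) diol; 18 1-bromo-2-methylprop-1-ene
Product: 20 bis(4-methylpent-3-enyl) diol (C6 and C19 bearing CH2CH2CH=CMe2), via bis(B-alkyl-9-BBN) 19 (not isolated)
Conditions: 9-BBN (excess), THF, rt; then 18, Pd(dppf)Cl2 (cat.), AsPh3, Cs2CO3, DMF/H2O, rt to 50 °C
Reagents that add atoms: 1-bromo-2-methylprop-1-ene (18), CC(C)=CBr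
Why: 9-BBN hydroborates the monosubstituted vinyl groups at the terminal carbon; B-alkyl Suzuki–Miyaura coupling with the vinyl bromide then forms C3–C4 and C21–C22 with the trisubstituted alkenes in place, which avoids SN2 chemistry at the neopentyl C5/C20.

Step 12
Reactants: 20 bis(homoprenyl) diol
Product: 21 C2-symmetric C10,C15-diketone (C11/C14 H β; C7/C18 OTBS α)
Conditions: Dess–Martin periodinane, NaHCO3, CH2Cl2, rt; work-up with K2CO3, MeOH, rt
Reagents that add atoms: none
Why: Dess–Martin oxidation of the secondary alcohols. C11 and C14, now alpha to a ketone, prefer the chair with the bridge equatorial (angular methyl axial, all other substituents equatorial), and the mild base secures this if any epimer came from step 8.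

Step 13
Reactants: 21 diketone
Product: 22 bis[(R)-epoxide] diketone ((3R)-2,3- and (22R)-22,23-epoxides)
Conditions: D-fructose-derived Shi ketone, KHSO5 (Oxone), K2CO3, Bu4NHSO4, MeCN/DMM/aq Na2B4O7 buffer, 0 °C
Reagents that add atoms: potassium peroxymonosulfate (Oxone), [K+].[O-]S(=O)(=O)OO
Why: Shi asymmetric epoxidation of the only alkenes present, the trisubstituted side-chain termini. The reagent controls C3 and C22; the D-fructose-derived ketone is expected to give the (R)-epoxides, and its enantiomer is used otherwise.

Step 14
Reactants: 22 bis-epoxide diketone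
Product: 23 C10-methylene C15-ketone (bis-epoxide, bis-silyl ether)
Conditions: Ph3PCH3Br (about one equivalent), KOt-Bu, toluene/THF, 0 °C to rt
Reagents that add atoms: methyltriphenylphosphonium bromide, C[P+](c1ccccc1)(c1ccccc1)c1ccccc1.[Br-]
Why: Wittig methylenation with one equivalent of ylide on a C2-symmetric diketone, where either carbonyl gives the same product. The step is statistical, recovered 22 is recycled, and base-induced epimerisation at C11/C14 runs toward the wanted equatorial arrangement.

Step 15
Reactants: 23 methylene ketone
Product: 25 C15 α-acetate with C15 methyl β (C10 methylene; bis-epoxide; C7/C18 OTBS), via lithium C15 alkoxide 24 (not isolated)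
Conditions: MeLi, Et2O/THF, −78 °C; then Ac2O, −78 to 0 °C
Reagents that add atoms: methyllithium, [Li]C; acetic anhydride, CC(=O)OC(C)=O
Why: Methyllithium adds to the C15 ketone from the equatorial β direction because the axial path is blocked by the syn-axial C19 methyl, giving the axial α-alkoxide. Trapping this with acetic anhydride avoids a forcing esterification of a hindered tertiary alcohol, and epoxides and silyl ethers are inert at −78 °C.

Step 16
Reactants: 25 tertiary acetate
Product: 27 bridged iodo ether (ring B as 7,10-epoxy-10-iodomethyl, a 7-oxabicyclo[2.2.1]heptane; free C18-OH; both epoxides; C15 acetate), via C7/C18 diol 26 (not isolated)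
Conditions: TBAF, AcOH, THF, rt to 45 °C; aqueous work-up; then NIS, NaHCO3, CH2Cl2, 0 °C, dark
Reagents that add atoms: N-iodosuccinimide, O=C1CCC(=O)N1I
Why: Buffered fluoride desilylation, then 5-exo iodoetherification: only the half with the C10 methylene has a hydroxyl–alkene pair, and the C7 hydroxyl attacks the tertiary carbon of the iodonium across ring B. This masks the C7 oxygen and the alkene together (the C10 centre is fixed by the bridge), while the C18 hydroxyl has no alkene partner and stays free.

Step 17
Reactants: 27 iodo ether
Product: 29 ring C/D diacetate iodo ether (ring D closed; C22 and C15 acetates; ring A epoxide intact), via ring D C22 alcohol 28 (not isolated)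
Conditions: CSA (cat.), CH2Cl2, 0 °C; then Ac2O, pyridine, DMAP, rt
Reagents that add atoms: acetic anhydride, CC(=O)OC(C)=O
Why: Acid-catalysed 7-endo-tet opening of the trisubstituted epoxide by the equatorial C18 hydroxyl at the tertiary C23 gives the trans-fused oxepane, with C22 keeping its oxygen and (R) configuration. The gated half has no hydroxyl to open its epoxide, and the new secondary alcohol is acetylated in the same flask.

Step 18
Reactants: 29 diacetate iodo ether
Product: 31 target CNP0412606.2, via hydroxy epoxide 30 (not isolated)
Conditions: Zn dust, NH4Cl, EtOH/THF, 40 °C; filter, concentrate; then CSA (cat.), CH2Cl2, 0 °C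
Reagents that add atoms: none
Why: Zinc-mediated reductive β-elimination of the β-iodo ether returns the C10 methylene and the C7 hydroxyl with C7 unchanged. The same 7-endo-tet epoxide opening then forms O1–C2 (ring A, trans-fused) and sets free the C3 hydroxyl as the last event, beside untouched acetates.

## Compound list

1 | 2-methoxy-6-methylbenzoic acid | COc1cccc(C)c1C(=O)O | starting material
2 | (S)-2-(methoxymethyl)pyrrolidine | COC[C@@H]1CCCN1 | starting material
3 | 2-methoxy-6-methylbenzoyl chloride | COc1cccc(C)c1C(Cl)=O | intermediate
4 | (S)-(2-methoxy-6-methylphenyl)[2-(methoxymethyl)pyrrolidin-1-yl]methanone | COC[C@@H]1CCCN1C(=O)c1c(C)cccc1OC | intermediate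
5 | benzylic lithium derivative of 4 | [Li]Cc1cccc(OC)c1C(=O)N1CCC[C@H]1COC | intermediate
6 | 1,2-bis{3-methoxy-2-[(S)-2-(methoxymethyl)pyrrolidine-1-carbonyl]phenyl}ethane | COC[C@@H]1CCCN1C(=O)c1c(OC)cccc1CCc1cccc(OC)c1C(=O)N1CCC[C@H]1COC | intermediate
7 | iodomethane | CI | starting material
8 | dipotassium bis(amide enolate) of doubly reduced 6 | COC[C@@H]1CCCN1C([O-])=C1C(OC)=CCC=C1CCC1=CCC=C(OC)C1=C([O-])N1CCC[C@H]1COC.[K+].[K+] | intermediate
9 | 1,2-bis{(6R)-5-methoxy-6-methyl-6-[(S)-2-(methoxymethyl)pyrrolidine-1-carbonyl]cyclohexa-1,4-dien-1-yl}ethane | COC[C@@H]1CCCN1C(=O)[C@@]2(C)C(OC)=CCC=C2CCC2=CCC=C(OC)[C@]2(C)C(=O)N1CCC[C@H]1COC | intermediate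
10 | 1,2-bis{(6R)-6-methyl-5-oxo-6-[(S)-2-(methoxymethyl)pyrrolidine-1-carbonyl]cyclohex-1-en-1-yl}ethane | COC[C@@H]1CCCN1C(=O)[C@@]2(C)C(=O)CCC=C2CCC2=CCCC(=O)[C@]2(C)C(=O)N1CCC[C@H]1COC | intermediate
11 | 1,2-bis{(5R,6R)-5-hydroxy-6-methyl-6-[(S)-2-(methoxymethyl)pyrrolidine-1-carbonyl]cyclohex-1-en-1-yl}ethane | COC[C@@H]1CCCN1C(=O)[C@@]2(C)[C@H](O)CCC=C2CCC2=CCC[C@@H](O)[C@]2(C)C(=O)N1CCC[C@H]1COC | intermediate
12 | bis(tert-butyldimethylsilyl) ether of 11 | COC[C@@H]1CCCN1C(=O)[C@@]2(C)[C@H](O[Si](C)(C)C(C)(C)C)CCC=C2CCC2=CCC[C@@H](O[Si](C)(C)C(C)(C)C)[C@]2(C)C(=O)N1CCC[C@H]1COC | intermediate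
13 | 1,2-bis{(5R,6S)-5-(tert-butyldimethylsilyloxy)-6-(hydroxymethyl)-6-methylcyclohex-1-en-1-yl}ethane | OC[C@@]1(C)[C@H](O[Si](C)(C)C(C)(C)C)CCC=C1CCC1=CCC[C@@H](O[Si](C)(C)C(C)(C)C)[C@]1(C)CO | intermediate
14 | bis(alkylborane) from 13 (BH2 β on C10 and C15; hydroxyls drawn free) | OC[C@@]1(C)[C@H](O[Si](C)(C)C(C)(C)C)CC[C@@H](B)[C@@H]1CC[C@H]1[C@H](B)CC[C@@H](O[Si](C)(C)C(C)(C)C)[C@]1(C)CO | intermediate
15 | bis-silyl ether tetraol (C5/C20 CH2OH; C10/C15 OH β; C11/C14 H β) | OC[C@@]1(C)[C@H](O[Si](C)(C)C(C)(C)C)CC[C@@H](O)[C@@H]1CC[C@H]1[C@H](O)CC[C@@H](O[Si](C)(C)C(C)(C)C)[C@]1(C)CO | intermediate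
16 | bis(hydroxy aldehyde) (C5 and C20 as CHO) | O=C[C@@]1(C)[C@H](O[Si](C)(C)C(C)(C)C)CC[C@@H](O)[C@@H]1CC[C@H]1[C@H](O)CC[C@@H](O[Si](C)(C)C(C)(C)C)[C@]1(C)C=O | intermediate
17 | bis(vinyl) diol (C6 and C19 bearing CH=CH2) | C=C[C@@]1(C)[C@H](O[Si](C)(C)C(C)(C)C)CC[C@@H](O)[C@@H]1CC[C@H]1[C@H](O)CC[C@@H](O[Si](C)(C)C(C)(C)C)[C@]1(C)C=C | intermediate
18 | 1-bromo-2-methylprop-1-ene | CC(C)=CBr | starting material
19 | bis(B-alkyl-9-BBN) from 17 (boron on C4 and C21; hydroxyls drawn free) | B1(C2CCCC1CCC2)CC[C@@]3(C)[C@H](O[Si](C)(C)C(C)(C)C)CC[C@@H](O)[C@@H]3CC[C@H]3[C@H](O)CC[C@@H](O[Si](C)(C)C(C)(C)C)[C@]3(C)CCB1C2CCCC1CCC2 | intermediate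
20 | bis(4-methylpent-3-enyl) diol | CC(C)=CCC[C@@]1(C)[C@H](O[Si](C)(C)C(C)(C)C)CC[C@@H](O)[C@@H]1CC[C@H]1[C@H](O)CC[C@@H](O[Si](C)(C)C(C)(C)C)[C@]1(C)CCC=C(C)C | intermediate
21 | C2-symmetric C10,C15-diketone | CC(C)=CCC[C@@]1(C)[C@H](O[Si](C)(C)C(C)(C)C)CCC(=O)[C@@H]1CC[C@H]1C(=O)CC[C@@H](O[Si](C)(C)C(C)(C)C)[C@]1(C)CCC=C(C)C | intermediate
22 | bis[(R)-epoxide] diketone | CC1(C)O[C@@H]1CC[C@@]2(C)[C@H](O[Si](C)(C)C(C)(C)C)CCC(=O)[C@@H]2CC[C@H]2C(=O)CC[C@@H](O[Si](C)(C)C(C)(C)C)[C@]2(C)CC[C@H]1OC1(C)C | intermediate
23 | C10-methylene C15-ketone bis-epoxide | CC1(C)O[C@@H]1CC[C@@]2(C)[C@H](O[Si](C)(C)C(C)(C)C)CCC(=C)[C@@H]2CC[C@H]2C(=O)CC[C@@H](O[Si](C)(C)C(C)(C)C)[C@]2(C)CC[C@H]1OC1(C)C | intermediate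
24 | lithium C15 alkoxide (O α, methyl β) | CC1(C)O[C@@H]1CC[C@@]2(C)[C@H](O[Si](C)(C)C(C)(C)C)CCC(=C)[C@@H]2CC[C@H]2[C@@](C)([O-])CC[C@@H](O[Si](C)(C)C(C)(C)C)[C@]2(C)CC[C@H]1OC1(C)C.[Li+] | intermediate
25 | C15 α-acetate, C10 methylene, bis-epoxide, C7/C18 bis-silyl ether | CC1(C)O[C@@H]1CC[C@@]2(C)[C@H](O[Si](C)(C)C(C)(C)C)CCC(=C)[C@@H]2CC[C@H]2[C@@](C)(OC(C)=O)CC[C@@H](O[Si](C)(C)C(C)(C)C)[C@]2(C)CC[C@H]1OC1(C)C | intermediate
26 | C7,C18-diol from 25 | CC1(C)O[C@@H]1CC[C@@]2(C)[C@H](O)CCC(=C)[C@@H]2CC[C@H]2[C@@](C)(OC(C)=O)CC[C@@H](O)[C@]2(C)CC[C@H]1OC1(C)C | intermediate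
27 | bridged iodo ether (C7–O–C10, C10 CH2I), free C18-OH | CC1(C)O[C@@H]1CC[C@@]2(C)[C@H]3CC[C@](CI)(O3)[C@@H]2CC[C@H]2[C@@](C)(OC(C)=O)CC[C@@H](O)[C@]2(C)CC[C@H]1OC1(C)C | intermediate
28 | iodo ether with ring D closed, C22-OH | CC1(C)O[C@@H]1CC[C@@]2(C)[C@H]3CC[C@](CI)(O3)[C@@H]2CC[C@H]2[C@@](C)(OC(C)=O)CC[C@H]3OC(C)(C)[C@H](O)CC[C@@]32C | intermediate
29 | iodo ether with rings C/D complete (C15 and C22 acetates) | CC1(C)O[C@@H]1CC[C@@]2(C)[C@H]3CC[C@](CI)(O3)[C@@H]2CC[C@H]2[C@@](C)(OC(C)=O)CC[C@H]3OC(C)(C)[C@H](OC(C)=O)CC[C@@]32C | intermediate
30 | C7-hydroxy (3R)-2,3-epoxide with C10 methylene, rings C/D complete | CC1(C)O[C@@H]1CC[C@@]2(C)[C@H](O)CCC(=C)[C@@H]2CC[C@H]2[C@@](C)(OC(C)=O)CC[C@H]3OC(C)(C)[C@H](OC(C)=O)CC[C@@]32C | intermediate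
31 | CNP0412606.2 (C3 alcohol, C10 methylene, C15 and C22 acetates) | C=C1CC[C@H]2OC(C)(C)[C@H](O)CC[C@]2(C)[C@H]1CC[C@@H]1[C@@]2(C)CC[C@@H](OC(C)=O)C(C)(C)O[C@@H]2CC[C@]1(C)OC(C)=O | target

## Step count and risks

Total: 18 steps. Longest linear sequence: 18 steps (1 to 31; 2, 7 and 18 enter along the way).

**Step 3 (key step).** Facial control may erode at one or both enolates. The bridge carbon makes each enolate carbon substituted on both sides, which can change the enolate geometry that the chelate model presupposes and so contaminate 9 with the (R,S) diastereomer; cleavage of C12–C13 or over-reduction are lesser concerns. Fallback: starting from 6, the reduction is quenched with NH4Cl instead of the iodide to give the bis(1,4-dihydro) amide F1. Its enolates are then formed by deprotonation with LDA in THF at −78 °C, under conditions where the enolate geometry can equilibrate, and methylated with iodomethane to return to 9. The sense of induction in this mode would first be checked on the monomer 4.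

**Step 5.** Reduction through a non-chelated conformer would deliver hydride anti to the carboxamide and give the C7/C18 epimers. Fallback: starting from 9, the amide is reduced first (LiH2N·BH3) and the enol ethers are hydrolysed on work-up to the bis(β-hydroxy ketone) F2. Hydroxyl-directed reduction with Me4NBH(OAc)3 (Evans–Saksena, internal hydride delivery from the C5/C20 oxygen) gives the anti diol F3. Exhaustive silylation gives the tetrasilyl ether F4, and PPTS in methanol removes the primary silyl groups to rejoin the route at 13.

**Step 7.** Hydride attack on the very hindered carboxamide carbon may stall, or the C–N bond may be retained to give the amine. Fallback: starting from 12, the amide is activated at oxygen with Tf2O and 2-fluoropyridine and the resulting iminium is reduced with Et3SiH, giving after hydrolysis the bis-aldehyde F5; NaBH4 then returns the route to 13.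

**Step 16.** The iodoetherification needs ring B in a boat. If it is slow, the iodonium is captured intermolecularly, or the hydroxy epoxides of 26 close before the gate is set. Fallback: starting from 25, the pairing is done with the silyl ethers themselves. Partial desilylation (one equivalent of buffered TBAF) gives the C18 mono-alcohol F6, whose free hydroxyl sits on the ring that carries the tertiary acetate and is therefore separable from its C7 isomer; the isomer and the diol are re-silylated to 25. Acid closure of ring D and acetylation give the C7 silyl ether F7, and desilylation returns to the route at 30.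

**Step 17.** While ring D closes, the bystander epoxide of the gated half may be opened, most plausibly through participation of the bridged ether oxygen; 6-exo opening at C22 is the second concern. Fallback: starting from 26, the gate is abandoned and both oxepanes are closed in one acid treatment to the C3,C22-diol F8. One equivalent of acetic anhydride in pyridine then acetylates statistically to 31; the C3 acetate isomer and the diacetate are returned to F8 with K2CO3 in methanol, which spares the tertiary acetate.

## Further compounds

F1 | step 3 | 1,2-bis{5-methoxy-6-[(S)-2-(methoxymethyl)pyrrolidine-1-carbonyl]cyclohexa-1,4-dien-1-yl}ethane (C6 epimers) | COC[C@@H]1CCCN1C(=O)C2C(OC)=CCC=C2CCC2=CCC=C(OC)C2C(=O)N1CCC[C@H]1COC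
F2 | step 5 | bis(β-hydroxy ketone) (C5/C20 CH2OH, C7/C18 ketones, ring alkenes) | OC[C@@]1(C)C(=O)CCC=C1CCC1=CCCC(=O)[C@]1(C)CO
F3 | step 5 | anti 1,3-diol (C7/C18 OH α, C5/C20 CH2OH) | OC[C@@]1(C)[C@H](O)CCC=C1CCC1=CCC[C@@H](O)[C@]1(C)CO
F4 | step 5 | tetrakis(tert-butyldimethylsilyl) ether of F3 | CC(C)(C)[Si](C)(C)OC[C@@]1(C)[C@H](O[Si](C)(C)C(C)(C)C)CCC=C1CCC1=CCC[C@@H](O[Si](C)(C)C(C)(C)C)[C@]1(C)CO[Si](C)(C)C(C)(C)C
F5 | step 7 | bis-aldehyde (C5 and C20 as CHO, ring alkenes, C7/C18 OTBS) | O=C[C@@]1(C)[C@H](O[Si](C)(C)C(C)(C)C)CCC=C1CCC1=CCC[C@@H](O[Si](C)(C)C(C)(C)C)[C@]1(C)C=O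
F6 | step 16 | C18 mono-alcohol of 25 (C7 OTBS kept) | CC1(C)O[C@@H]1CC[C@@]2(C)[C@H](O[Si](C)(C)C(C)(C)C)CCC(=C)[C@@H]2CC[C@H]2[C@@](C)(OC(C)=O)CC[C@@H](O)[C@]2(C)CC[C@H]1OC1(C)C
F7 | step 16 | C7 silyl ether with rings C/D complete (C15 and C22 acetates), ring A epoxide | CC1(C)O[C@@H]1CC[C@@]2(C)[C@H](O[Si](C)(C)C(C)(C)C)CCC(=C)[C@@H]2CC[C@H]2[C@@](C)(OC(C)=O)CC[C@H]3OC(C)(C)[C@H](OC(C)=O)CC[C@@]32C
F8 | step 17 | C3,C22-diol (22-deacetyl 31) | C=C1CC[C@H]2OC(C)(C)[C@H](O)CC[C@]2(C)[C@H]1CC[C@@H]1[C@@]2(C)CC[C@@H](O)C(C)(C)O[C@@H]2CC[C@]1(C)OC(C)=O
A1 | alternative 1 | ring C/D diol with C14 vinyl group | C=C[C@@H]1[C@@]2(C)CC[C@@H](O)C(C)(C)O[C@@H]2CC[C@]1(C)O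
A2 | alternative 2 | ring A/B bicycle with C10 methylene and C12 silyl ether | C=C1CC[C@H]2OC(C)(C)[C@H](O)CC[C@]2(C)[C@H]1CO[Si](c1ccccc1)(c1ccccc1)C(C)(C)C
A3 | alternative 3 | ring C/D β-hydroxy aldehyde | O=C[C@@H]1[C@@]2(C)CC[C@@H](OC(C)=O)C(C)(C)O[C@@H]2CC[C@]1(C)O
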